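Time is what to watch in this flask, held against the pace at which crystals empty the solution.

    J ⇌ Z (K1 = 2.1, k1 = 1.32 s⁻¹)
    J ⇌ Q (K2 = 11, k2 = 0.770 s⁻¹)
    D ⇌ Z, rate k3*(cs3 - [Z]) while solid is left; crystals form when [Z] > cs3 (cs3 = 0.20 mM, k3 = 0.211 s⁻¹)
    E → J (k4 = 0.179 s⁻¹)

E 10 mM; time 30 s

- Z and D together at 30 s, in percent of the E charged
- the change that raises the amount of Z and D together at 30 s, in percent of the E charged most ("none" if none brings more than 2 percentage points) (Wednesday's / Sunday's / none)
- amount of Z and D together at 30 s, in percent of the E charged, after Wednesday's

- Wednesday's: doubling the solubility in step 3, all else as stated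
- Sunday's: doubling the dissolution coefficient of step 3, all else as stated

- what is said of Z includes D
- D is a solid; its amount is given per volume of the solution
- run time (flask): 30 s

I count turnovers. J exchanges with Z and Q at relaxation half-lives of 0.356 s and 0.825 s, far shorter than 30 s, so I treat J, Z and Q as a single dissolved stock. Z is made from J at 1.32 s⁻¹ and leaves at 0.840 s⁻¹, back to J and into crystals, so I put [Z] at 1.57 times [J]. With [Q] taken at 11 times [J], dissolved Z is 11.6% of the stock. The drain time, the inverse of the dissolution coefficient times that share, is 40.9 s. The feed from E costs a mean delay of 5.59 s, so the flask gets 0.597 turnovers, and I commit to 51.3% for y. I drop the solubility, which overstates the drain, and let Q fill at once, which understates it. Sunday's shortens the drain time to 25.0 s, giving 65.9%. Wednesday's leaves it unchanged but shrinks the excess over solubility, so I expect a fall and give no figure.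

The forecast says 50.9% (from 49.5% to 52.5%), 46.5% after Wednesday's, and Sunday's as its choice, with about 62% after that change against my 65.9%: “speeds the drain out of the Q reservoir”. The flask gives 51.1%, 46.4% after Wednesday's, and Sunday's, worth 11 percentage points.

Part of the gap to full conversion lies in the stock parked in Q together with the early reading. At 30.0 s Q holds 45.1% of the E charged, and with the early reading taken away, the same flask read at 300 s stands at 88.4%. With the path from J to Q taken away, the share becomes 61.1%, the drain time 7.75 s, and the count 3.15 turnovers, which reckons to 98.3%; that run stands at 96.7%.

The constants used here belong to no real substance; the result is computed.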